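A small charge of catalyst sits in each flask, and the thing to find is how much of what happens runs on the catalyst and how much runs on the clock.

| setting | dawn | winter | noon | midnight | delta | epsilon | gamma | eta | theta |
|---|---|---|---|---|---|---|---|---|---|
| substrate | 10 mM | 10 mM | 10 mM | 18 mM | 10 mM | 40 mM | 10 mM | 15 mM | 10 mM |
| catalyst | 0.038 mM | 0.079 mM | 0.22 mM | 0.12 mM | 0.12 mM | 0.060 mM | 0.20 mM | 0.12 mM | 0.030 mM |
| temperature | 45 °C | 75 °C | 45 °C | 75 °C | 80 °C | 60 °C | 50 °C | 100 °C | 80 °C |
| remark | run made earlier | run made earlier | run made earlier | run made earlier |  |  |  |  |  |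
| time |  |  |  |  | 2.0 min | 2.0 min | 2.0 min | 2.0 min | 2.0 min |

dawn run (percent of the substrate charged)

| time / min | target / % | substrate / % |
|---|---|---|
| 1.00 | 13.2 | 79.2 |
| 2.50 | 25.3 | 59.5 |
| 4.00 | 34.6 | 44.7 |
| 8.00 | 39.5 | 27.6 |

winter run (percent of the substrate charged)

| time / s | target / % | substrate / % |
|---|---|---|
| 10.0 | 17.0 | 70.7 |
| 20.0 | 23.2 | 57.5 |
| 40.0 | 28.0 | 46.6 |
| 60.0 | 26.8 | 39.8 |
| 80.0 | 21.9 | 37.1 |

noon run (percent of the substrate charged)

| time / min | target / % | substrate / % |
|---|---|---|
| 1.33 | 42.5 | 32.6 |
| 3.00 | 38.8 | 20.2 |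
| 5.00 | 31.4 | 18.1 |
| 6.00 | 26.9 | 15.7 |
| 8.00 | 22.1 | 14.2 |

midnight run (percent of the substrate charged)

| time / s | target / % | substrate / % |
|---|---|---|
| 10.0 | 23.7 | 65.7 |
| 12.0 | 23.6 | 61.1 |
| 25.0 | 26.2 | 50.1 |
| 40.0 | 25.8 | 43.3 |
| 80.0 | 20.7 | 34.9 |

(scatter of a reading: 1 percentage point)

- what was read earlier has a scatter of 1 percentage point, one standard deviation

- all flasks from highest to lowest amount of target, in percent of the substrate charged, at 2.0 min (delta / epsilon / gamma / eta / theta)
- the amount of target, in percent of the substrate charged of the flask you put first, at 2.0 min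
- the amount of target, in percent of the substrate charged of the flask you put last, at 2.0 min

Call catalyst times time the dose. At fixed catalyst the catalysed loss is pseudo-first-order, so if catalyst did the work by itself, equal doses would leave equal substrate. The winter run at 60.0 s and the midnight run at 40.0 s had nearly equal doses, 0.0790 mM·min and 0.0800 mM·min. Yet winter, longer on the clock, held 39.8% of the substrate charged against 43.3%. Read as a first-order loss, that gap is a leak of 0.253 min⁻¹ at 75 °C.

That gap of 3.5 percentage points rests on two readings, each with a scatter of 1 point, so take a second way. Winter began by losing substrate at 2.08 min⁻¹, but between its last two readings at 0.211 min⁻¹, so the comparison has drifted, and that late reading lies close to the leak.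

Dawn at 8.00 min and noon at 1.33 min, with doses of 0.304 mM·min and 0.293 mM·min, give 0.0250 min⁻¹ at 45 °C. Going on by that ratio for a sixth of the span, you reach the loss of substrate that runs on the clock at 80 °C, the leak, 0.372 min⁻¹.

Now read a flask two ways: by dose, on the run with the same dose, and then also shrunk by the leak over its extra clock. Gamma has a dose of 0.400 mM·min, which noon reaches at 1.82 min with about 41.4% of target. With the leak read at 45 °C, the shrink factor over gamma's extra clock is 0.995, so the ways agree. Theta's dose, 0.0600 mM·min, is reached by winter at 0.759 min with 27.7%, but the leak shrinks that to 17.4%. The ways part here, and dose by itself is the one that cheats, as the winter and midnight pair showed.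

The forecast gives gamma > epsilon > theta > delta > eta, with top 39% and low 3%, on the ground that “dawn and noon fall on one curve”. It has 25 for theta against your 17.4%.

The flasks give gamma > epsilon > theta > delta > eta, with 37.3% and 1.10%, so the forecast stands.

    substrate + catalyst ⇌ target + catalyst, rate k1*[substrate]*[catalyst] forward; the back reaction follows from the equilibrium constant (K = 0.463, k = 433 L mol⁻¹ s⁻¹, Ea = 49.0 kJ mol⁻¹, ΔH = −30.0 kJ mol⁻¹)
    substrate + catalyst ⇌ isomer of the product + catalyst, rate k2*[substrate]*[catalyst] forward; the back reaction follows from the equilibrium constant (K = 0.640, k = 113 L mol⁻¹ s⁻¹, Ea = 39.0 kJ mol⁻¹, ΔH = −79.0 kJ mol⁻¹)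
    substrate → uncatalysed product (k = 0.00716 s⁻¹, Ea = 86.0 kJ mol⁻¹)
    (constants at 80 °C)

In theta, from 1.00 min to 2.00 min, substrate fell from 42.0% to 28.7% while uncatalysed product rose from 26.6% to 41.4%, which on the mean substrate is 0.418 min⁻¹ beside the leak of 0.372 min⁻¹. Delta, with 0.12 mM of catalyst against theta's 0.030 mM, gives 0.423 min⁻¹ over the same minute. The forecast's order would fail on a run like eta at 75 °C, which holds more target than theta, 17.1% against 16.2%.

Readings and results were generated by integration on assumed constants; the scatter is artificial.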